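(The readings were generated by integration with constants of no real substance; noise was put on by code.)

Run epsilon lost left-handed substrate at 2.89 mM/min over its first 4.00 min. The bench rule is therefore a straight line at that slope, zero-order in c(left-handed substrate).

all flasks: free catalyst 20 µM
- alpha: left-handed substrate 20 mM; right-handed substrate 20 mM; protic impurity 2 mM; solid reagent 60 mM; run made earlier
- epsilon: left-handed substrate 20 mM; right-handed substrate 20 mM; protic impurity 8 mM; solid reagent 60 mM; run made earlier
- beta: left-handed substrate 40 mM; right-handed substrate 40 mM; protic impurity 4 mM; solid reagent 60 mM; run made earlier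
- flask: left-handed substrate 20 mM; right-handed substrate 20 mM; protic impurity 4.00 mM; solid reagent 60.0 mM; time 50 min

- alpha (time / min: right-handed substrate / %, left-handed substrate / %, left-handed product / %): 10.0: 47.3, 0, 50.1; 20.0: 42.7, 0, 49.9; 30.0: 36.7, 0, 49.4; 40.0: 31.7, 0.2, 49.9; 50.0: 28.7, 0, 49.6
- epsilon (time / min: right-handed substrate / %, left-handed substrate / %, left-handed product / %): 4.00: 49.9, 21.1, 27.9; 12.0: 46.9, 0.8, 50.1; 25.0: 39.2, 0.2, 50.3; 40.0: 32.7, 0, 49.9; 50.0: 29.6, 0, 50.2
- beta (time / min: right-handed substrate / %, left-handed substrate / %, left-handed product / %): 4.00: 49.8, 34.5, 14.8; 12.0: 48.7, 5.3, 45.3; 25.0: 44.7, 0.2, 49.9; 40.0: 38.9, 0.4, 50.6; 50.0: 36.8, 0.2, 48.8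

(readings scatter by 0.5 percentage points)

- free catalyst is single-handed; left-handed substrate and right-handed substrate are mirror images of each other, charged as a racemate, each of them at the stated concentration
- as a solid, counted per litre of solution: solid reagent
- at the start none of the solid reagent is in solution

1. whether the excess of right-handed substrate over left-handed substrate among what is left of the two reaches 80% by 50 min (no / yes)
2. the highest excess of right-handed substrate over left-handed substrate among what is left of the two up to 50 min

The wanted 80% excess means that c(left-handed substrate) has fallen to 0.111 of c(right-handed substrate). In the flask, with c(right-handed substrate) still at its charge, the straight line reaches that point at 6.15 min. Going round once more, c(right-handed substrate) is put in at epsilon's value for 12.0 min, 18.8 mM, which gives 6.20 min. This is the crossing time: the charge of left-handed substrate less the remainder the excess allows, divided by the slope.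

The line has a border. Run beta at 12.0 min still held 4.24 mM of left-handed substrate, where the line gives 5.32 mM. The flask's remainder of 2.22 mM is about half of the lowest level beta checks, so the crossing lies beyond that check, but 6.20 min is far earlier than 50 min. The reckoning here therefore says yes, with the excess ending close to 100%.

The forecast says yes with a top of 99.5%, also reading that “the left-handed substrate is consumed at a nearly constant rate”, and places the crossing at 8 to 10 min, against 6.20 min here.

    free catalyst + left-handed substrate ⇌ catalyst intermediate A (K = 1100 /M, k = 7070 /M/s)
    free catalyst + right-handed substrate ⇌ catalyst intermediate B (K = 11.0 /M, k = 10300 /M/s)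
    partner + catalyst intermediate A → free catalyst + left-handed product (k = 475 /M/s)
    partner + catalyst intermediate B → free catalyst + right-handed product (k = 174 /M/s)
    partner + protic impurity → quenched reagent (k = 0.0870 /M/s)
    solid reagent ⇌ partner, rate k6*(cs6 - [partner]) while solid is left; crystals form when [partner] > cs6 (solubility = 6.40 mM, k = 0.112 /s)
    partner ⇌ dormant form (K = 0.855, k = 0.0289 /s)

The flask gives yes, with a top of 100%. It reaches 80% at 6.54 min, against the crossing time of 6.20 min, with right-handed substrate at 49.4% of the two substrates charged. On run beta, with epsilon's slope and c(right-handed substrate) at its 12.0 min reading, the crossing time comes to 12.3 min. Beta's readings at 12.0 min give an excess of 80.4%.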